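Amounts first: each flask starts with 0.14 M of G, and I want the J standing at 30 min.

| setting | Wednesday's | Monday's | dusk | autumn |
|---|---|---|---|---|
| G | 0.070 M | 0.28 M | 0.14 M | 0.14 M |
| Z | 0.05 mol% (in portions, 4) | 0.05 mol% (in portions, 4) | 0.05 mol% | 0.05 mol% (in portions, 4) |
| temperature | 45 °C | 56 °C | 60 °C | 40 °C |
| remark | run made earlier; portions every 8.0 min | run made earlier; portions every 8.0 min | everything together at the start | the portions of Z follow each other after 8.0 min, the first at the start |
| time |  |  | 30 min | 30 min |

- which of the two ends with the higher amount of J, in percent of the G charged ("neither" if they lie within 2 percentage points) (dusk / autumn / neither)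
- J at the end, in percent of the G charged, dusk
- J at the end, in percent of the G charged, autumn

- Wednesday's (time / min: J / %, G / %): 2.00: 2.2, 98.6; 6.00: 3.9, 93.5; 12.0: 6.8, 85.6; 15.0: 8.2, 82.9; 25.0: 10.5, 67.7
- Monday's (time / min: J / %, G / %): 0.833: 1.1, 99.0; 2.50: 1.5, 96.7; 5.00: 2.7, 91.8; 6.00: 3.7, 92.3; 12.0: 6.5, 82.7

(scatter of a reading: 0.5 percentage points)

- the earlier runs were read with a standard deviation of 0.5 percentage points
- a reading or a percentage of J counts all its forms, free or not
- a reading of G is of its free form alone

In both runs G falls faster than J rises, so J is not a running total: some of the G lost does not stand as J. The gap, the part of the charge read neither as G nor as J, grows, so I divide the mean J over a stretch by the growth rate of the gap. I call this the holding time h of J, the inverse of a pseudo-first-order loss constant. Wednesday's last stretch reads 7.92 min. Monday's reads 6.08 min, though each carries the scatter of 0.5 percentage points.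

Wednesday's h is shorter than the run, and as a rough estimate of my own I put J at the end at the mean rate of G loss times h, though later portions of Z may carry J past that. Wednesday's figures give 10.2%, my figure for autumn. Monday's give 8.76%, and dusk runs hotter than Monday, so I take that as a top for dusk and lean to autumn.

The forecast differs: dusk, with 15% (8% to 28%) for dusk and 11.5% (9% to 14.5%) for autumn, in its words “I lean to dusk, not firmly”.

Dusk ends at 2.30% and autumn at 16.5%.

    Z → L (k = 5.00 × 10⁻⁴ min⁻¹, Ea = 214 kJ mol⁻¹)
    G + Z → J + Z, rate k2*[G]^2.5*[Z]/(1 + ([G]/Kh2)^2.5) (39.0 mM, k = 10000 L²·⁵ mol⁻²·⁵ s⁻¹, Ea = 30.0 kJ mol⁻¹)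
    J → D (k = 0.0850 min⁻¹, Ea = 96.0 kJ mol⁻¹)
    G + J ⇌ X, settled at all times (K = 8.30 L mol⁻¹, ΔH = −4.00 kJ mol⁻¹)
    2 Z ⇌ Q, settled at all times (K = 2.70 × 10⁵ L mol⁻¹, ΔH = −24.0 kJ mol⁻¹)
    (constants at 40 °C)

The half-life of free J by its loss to D is 8.2 min in autumn and 0.89 min at the end of dusk, shorter there, and h from half time to the end is 16.0 min in autumn against 1.94 min in dusk. In the neighbouring flask, the dusk recipe at 45 °C, G falls to 48%, so Wednesday's h gives 13.7% of J, and that flask ends at 15.3%.

The readings stem from a simulated flask on assumed constants; the scatter is artificial.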